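The route hinges on disconnecting C3–C4 in the dihydropyran ring (O1, C2, C3, C4, C4a, C8a). The feature used is the C3 carbinol beside the benzylic C4 methylene, held between arene carbon C4a and quaternary C2, which has no hydrogen to enolise: a deoxygenated α-hydroxy ketone. A chiral triazolylidene carbene converts the C4a formyl group of a methoxymethyl-protected dialdehyde into a nucleophilic acyl equivalent, which attacks the aldehyde of the ortho O–C(CH3)2–CHO arm. That single step makes the C3–C4 bond, the pyranone ring and the C3 configuration. The precursor is a pentasubstituted benzaldehyde bearing this arm, the prenyl group and the arylethyl chain.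

Key step: step 12

Remarks on the chemistry (assumptions and design choices)
- Chroman numbering (O1, C2, C3, C4, C4a, C5–C8, C8a) is used for all bicyclic compounds; MOM = methoxymethyl.
- The spatial arrangement at C3 is the same in 19–24. The descriptor is S in ketone 19, where the C4 carbonyl outranks C2, and R in 20–24.
- The triazolium salt enantiomer that furnishes the 3S ketone is the one used. The sense of induction has to be checked on the first run.
- Both ring bromines are introduced on the resorcinol-derived aldehyde before the catechol ring is attached, so no second electron-rich arene is present during bromination.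
- Electron-donating acetals are kept on O7 and on the catechol. They tolerate carbene, hydride, tin hydride and base, and they keep the O1 aryloxide a poor leaving group.

Step 1
Reactants: 1 3,5-dihydroxybenzaldehyde
Product: 2 3,5-bis(methoxymethoxy)benzaldehyde
Conditions: NaH, MOMCl, DMF, 0 °C → rt
Reagents that add atoms: chloromethyl methyl ether, COCCl
Why: Williamson-type O-alkylation of both phenoxides gives the bis-acetal; the non-enolisable aldehyde is untouched.

Step 2
Reactants: 2 3,5-bis(methoxymethoxy)benzaldehyde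
Product: 3 2,6-dibromo-3,5-bis(methoxymethoxy)benzaldehyde
Conditions: NBS (2.2 equiv), MeCN, 0 °C → rt, dark
Reagents that add atoms: N-bromosuccinimide, O=C1CCC(=O)N1Br
Why: Electrophilic aromatic bromination should enter twice at the positions para to one acetal oxygen and ortho to the other (C2 and C6), sparing the crowded C4 between the two acetals.

Step 3
Reactants: 3 2,6-dibromo-3,5-bis(methoxymethoxy)benzaldehyde
Product: 4 2,4-dibromo-3-ethenyl-1,5-bis(methoxymethoxy)benzene
Conditions: Ph3PCH3Br, KOt-Bu, THF, 0 °C → rt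
Reagents that add atoms: methyltriphenylphosphonium bromide, C[P+](c1ccccc1)(c1ccccc1)c1ccccc1.[Br-]
Why: Wittig methylenation with the small non-stabilised ylide works on doubly ortho-substituted benzaldehydes and leaves aryl bromides alone.

Step 4
Reactants: 5 4-bromobenzene-1,2-diol
Product: 6 4-bromo-1,2-bis(methoxymethoxy)benzene
Conditions: NaH, MOMCl, DMF, 0 °C → rt
Reagents that add atoms: chloromethyl methyl ether, COCCl
Why: Williamson-type O-alkylation of the catechol dianion gives the bis-acetal.

Step 5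
Reactants: 4 2,4-dibromo-3-ethenyl-1,5-bis(methoxymethoxy)benzene; 6 4-bromo-1,2-bis(methoxymethoxy)benzene
Product: 8 2,4-dibromo-3-{2-[3,4-bis(methoxymethoxy)phenyl]ethyl}-1,5-bis(methoxymethoxy)benzene, via primary alkylborane 7 (not isolated)
Conditions: 9-BBN, THF, rt → 50 °C; then 6 (1.3 equiv), PdCl2(dppf) (3 mol %; dppf = 1,1′-bis(diphenylphosphino)ferrocene), aq. NaOH (3 M), THF, 60 °C
Reagents that add atoms: none
Why: Anti-Markovnikov hydroboration followed by B-alkyl Suzuki–Miyaura coupling; zerovalent palladium should insert into the unhindered C–Br bond of 6 far faster than into the two electron-rich C–Br bonds of 7, each flanked by two ortho substituents.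

Step 6
Reactants: 8 2,4-dibromo-3-{2-[3,4-bis(methoxymethoxy)phenyl]ethyl}-1,5-bis(methoxymethoxy)benzene; 9 1-bromo-3-methylbut-2-ene (prenyl bromide)
Product: 11 2-bromo-3-{2-[3,4-bis(methoxymethoxy)phenyl]ethyl}-1,5-bis(methoxymethoxy)-4-(3-methylbut-2-enyl)benzene, via aryllithium 10 (not isolated)
Conditions: n-BuLi (1.0 equiv), THF, –78 °C; CuBr·SMe2 (10 mol %), 9, –78 → 0 °C
Reagents that add atoms: none
Why: Bromine–lithium exchange on the symmetrical dibromide gives one acetal-chelated aryllithium, and copper-catalysed allylic substitution at the primary carbon of prenyl bromide (SN2) gives the linear prenyl group.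

Step 7
Reactants: 11 2-bromo-3-{2-[3,4-bis(methoxymethoxy)phenyl]ethyl}-1,5-bis(methoxymethoxy)-4-(3-methylbut-2-enyl)benzene
Product: 13 2-{2-[3,4-bis(methoxymethoxy)phenyl]ethyl}-4,6-bis(methoxymethoxy)-3-(3-methylbut-2-enyl)benzaldehyde, via aryllithium 12 (not isolated)
Conditions: n-BuLi (1.1 equiv), THF, –78 °C; DMF, –78 °C → rt; H2O
Reagents that add atoms: N,N-dimethylformamide, CN(C)C=O
Why: The second bromine–lithium exchange is much faster at –78 °C than ortho-metalation or allylic deprotonation, and formylation with DMF (Bouveault aldehyde synthesis) gives the aldehyde on hydrolysis.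

Step 8
Reactants: 13 2-{2-[3,4-bis(methoxymethoxy)phenyl]ethyl}-4,6-bis(methoxymethoxy)-3-(3-methylbut-2-enyl)benzaldehyde
Product: 14 2-{2-[3,4-bis(methoxymethoxy)phenyl]ethyl}-6-hydroxy-4-(methoxymethoxy)-3-(3-methylbut-2-enyl)benzaldehyde
Conditions: HCl (cat.), MeOH–THF, rt, monitored; NaHCO3 quench
Reagents that add atoms: none
Why: Acid-catalysed acetal methanolysis should be fastest for the acetal ortho to the formyl group, because the departing phenol is stabilised by its hydrogen bond to the carbonyl oxygen; the phenol next to the prenyl group stays masked, so no chroman can close.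

Step 9
Reactants: 14 2-{2-[3,4-bis(methoxymethoxy)phenyl]ethyl}-6-hydroxy-4-(methoxymethoxy)-3-(3-methylbut-2-enyl)benzaldehyde; 15 ethyl 2-bromo-2-methylpropanoate
Product: 16 ethyl 2-[3-{2-[3,4-bis(methoxymethoxy)phenyl]ethyl}-2-formyl-5-(methoxymethoxy)-4-(3-methylbut-2-enyl)phenoxy]-2-methylpropanoate
Conditions: K2CO3, 15 (3 equiv), DMF, 70 °C
Reagents that add atoms: none
Why: Williamson ether synthesis with a tertiary α-bromo ester, as in aryloxyisobutyrate preparations; the product has no α-hydrogen, so it cannot condense with the neighbouring aldehyde.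

Step 10
Reactants: 16 ethyl 2-[3-{2-[3,4-bis(methoxymethoxy)phenyl]ethyl}-2-formyl-5-(methoxymethoxy)-4-(3-methylbut-2-enyl)phenoxy]-2-methylpropanoate
Product: 17 2-[3-{2-[3,4-bis(methoxymethoxy)phenyl]ethyl}-2-(hydroxymethyl)-5-(methoxymethoxy)-4-(3-methylbut-2-enyl)phenoxy]-2-methylpropan-1-ol
Conditions: LiAlH4, THF, 0 °C; aq. NaOH work-up
Reagents that add atoms: none
Why: Hydride reduction takes both the ester and the aryl aldehyde to primary alcohols, while acetals and the alkene are inert.

Step 11
Reactants: 17 2-[3-{2-[3,4-bis(methoxymethoxy)phenyl]ethyl}-2-(hydroxymethyl)-5-(methoxymethoxy)-4-(3-methylbut-2-enyl)phenoxy]-2-methylpropan-1-ol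
Product: 18 2-[3-{2-[3,4-bis(methoxymethoxy)phenyl]ethyl}-2-formyl-5-(methoxymethoxy)-4-(3-methylbut-2-enyl)phenoxy]-2-methylpropanal
Conditions: Dess–Martin periodinane (2.6 equiv), NaHCO3, CH2Cl2, 0 °C → rt; used without delay
Reagents that add atoms: none
Why: Dess–Martin oxidation of both primary alcohols under buffered neutral conditions avoids ionisation of the electron-rich benzylic alcohol, and the α-quaternary aldehyde formed cannot enolise.

Step 12
Reactants: 18 2-[3-{2-[3,4-bis(methoxymethoxy)phenyl]ethyl}-2-formyl-5-(methoxymethoxy)-4-(3-methylbut-2-enyl)phenoxy]-2-methylpropanal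
Product: 19 (3S)-5-{2-[3,4-bis(methoxymethoxy)phenyl]ethyl}-3-hydroxy-7-(methoxymethoxy)-2,2-dimethyl-6-(3-methylbut-2-enyl)chroman-4-one
Conditions: cis-2-(pentafluorophenyl)-5a,10b-dihydro-4H,6H-indeno[2,1-b][1,2,4]triazolo[4,3-d][1,4]oxazin-2-ium tetrafluoroborate (15 mol %, the enantiomer that gives the 3S ketone), i-Pr2NEt (15 mol %), 4 Å molecular sieves, toluene, 0 °C; crude product reduced at once
Reagents that add atoms: none
Why: Proposed new method: the carbene freed from the triazolium salt adds to the aryl aldehyde on C4a, proton transfer gives the Breslow enaminol, this adds to the tethered aldehyde carbon (C3) and collapse releases the carbene and the α-hydroxy ketone; the closest known reaction type is the triazolium-catalysed enantioselective cyclisation of 2-(2-oxoalkoxy)benzaldehydes onto a ketone, so an aldehyde acceptor on this ring system is untested. The pyranone ring closes in a 6-exo-trig mode (attack on C3, its C=O outside the new ring), helped by the gem-dimethyl group on C2. C3 is set by the chiral carbene: the indane backbone shields one face of the enaminol and a hydrogen bond from its hydroxyl to the incoming carbonyl oxygen fixes which face of the C3 aldehyde is attacked. Two selectivities are needed, donor/acceptor role and enantioface: only the aryl carbinol adduct has a benzylic, conjugation-stabilised C–H from which the enaminol can form, whereas the aldehyde on the quaternary carbon is neopentyl-like, cannot enolise and is activated as an electrophile by its α-aryloxy group, and ring closure outruns intermolecular coupling. The chroman-4-one is also the conjugated, more stable acyloin isomer, and the donor acetal on O7 keeps the O1 aryloxide a poor leaving group. A weak base at 0 °C and immediate reduction protect the C3–H next to the ketone from epimerisation.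

Step 13
Reactants: 19 (3S)-5-{2-[3,4-bis(methoxymethoxy)phenyl]ethyl}-3-hydroxy-7-(methoxymethoxy)-2,2-dimethyl-6-(3-methylbut-2-enyl)chroman-4-one
Product: 20 (3R,4R)-5-{2-[3,4-bis(methoxymethoxy)phenyl]ethyl}-7-(methoxymethoxy)-2,2-dimethyl-6-(3-methylbut-2-enyl)chromane-3,4-diol (cis)
Conditions: NaBH4, MeOH–THF, –20 °C
Reagents that add atoms: none
Why: Borohydride reduction of the aryl ketone should deliver hydride anti to the axial methyl group on C2 and give mainly the cis-diol; C3 is untouched and the new C4 centre is removed two steps later.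

Step 14
Reactants: 20 (3R,4R)-5-{2-[3,4-bis(methoxymethoxy)phenyl]ethyl}-7-(methoxymethoxy)-2,2-dimethyl-6-(3-methylbut-2-enyl)chromane-3,4-diol
Product: 21 (3R,4R)-5-{2-[3,4-bis(methoxymethoxy)phenyl]ethyl}-7-(methoxymethoxy)-2,2-dimethyl-6-(3-methylbut-2-enyl)chromane-3,4-diyl thionocarbonate (cis-fused 1,3-dioxolane-2-thione)
Conditions: 1,1′-thiocarbonyldiimidazole, DMAP (cat.), toluene, 80 °C
Reagents that add atoms: 1,1′-thiocarbonyldiimidazole, S=C(n1ccnc1)n1ccnc1
Why: A cis-1,2-diol closes readily to the five-membered cyclic thionocarbonate by double acyl transfer from thiocarbonyldiimidazole.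

Step 15
Reactants: 21 (3R,4R)-5-{2-[3,4-bis(methoxymethoxy)phenyl]ethyl}-7-(methoxymethoxy)-2,2-dimethyl-6-(3-methylbut-2-enyl)chromane-3,4-diyl thionocarbonate
Product: 23 (3R)-5-{2-[3,4-bis(methoxymethoxy)phenyl]ethyl}-7-(methoxymethoxy)-2,2-dimethyl-6-(3-methylbut-2-enyl)chroman-3-ol, via S-stannyl thiocarbonate 22 (not isolated)
Conditions: Bu3SnH, AIBN (cat.), toluene, 100 °C; then aq. NaOH, THF, rt
Reagents that add atoms: none
Why: Barton–McCombie-type radical deoxygenation of a cyclic thionocarbonate: the stannyl radical adds to sulfur and the ring opens at C4–O, the bond that gives the benzylic radical, which takes hydrogen from Bu3SnH; hydrolysis of 22 frees the C3 alcohol with its configuration intact.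

Step 16
Reactants: 23 (3R)-5-{2-[3,4-bis(methoxymethoxy)phenyl]ethyl}-7-(methoxymethoxy)-2,2-dimethyl-6-(3-methylbut-2-enyl)chroman-3-ol
Product: 24 (3R)-5-[2-(3,4-dihydroxyphenyl)ethyl]-2,2-dimethyl-6-(3-methylbut-2-enyl)chromane-3,7-diol
Conditions: HCl (1 M in MeOH), rt, argon
Reagents that add atoms: none
Why: Acid-catalysed methanolysis removes the three aryl acetals; dilute acid at room temperature should leave the prenyl double bond, the adjacent free phenol and the tertiary ether untouched.

Compound list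
1 | 3,5-dihydroxybenzaldehyde | O=Cc1cc(O)cc(O)c1 | starting material
2 | 3,5-bis(methoxymethoxy)benzaldehyde | O=Cc1cc(OCOC)cc(OCOC)c1 | intermediate
3 | 2,6-dibromo-3,5-bis(methoxymethoxy)benzaldehyde | O=Cc1c(Br)c(OCOC)cc(OCOC)c1Br | intermediate
4 | 2,4-dibromo-3-ethenyl-1,5-bis(methoxymethoxy)benzene | C=Cc1c(Br)c(OCOC)cc(OCOC)c1Br | intermediate
5 | 4-bromobenzene-1,2-diol | Oc1ccc(Br)cc1O | starting material
6 | 4-bromo-1,2-bis(methoxymethoxy)benzene | COCOc1ccc(Br)cc1OCOC | intermediate
7 | 9-{2-[2,6-dibromo-3,5-bis(methoxymethoxy)phenyl]ethyl}-9-borabicyclo[3.3.1]nonane (not isolated) | COCOc1cc(OCOC)c(Br)c(CCB2C3CCCC2CCC3)c1Br | intermediate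
8 | 2,4-dibromo-3-{2-[3,4-bis(methoxymethoxy)phenyl]ethyl}-1,5-bis(methoxymethoxy)benzene | COCOc1cc(OCOC)c(Br)c(CCc2ccc(OCOC)c(OCOC)c2)c1Br | intermediate
9 | 1-bromo-3-methylbut-2-ene (prenyl bromide) | CC(C)=CCBr | starting material
10 | {3-bromo-2-{2-[3,4-bis(methoxymethoxy)phenyl]ethyl}-4,6-bis(methoxymethoxy)phenyl}lithium (not isolated) | COCOc1cc(OCOC)c(Br)c(CCc2ccc(OCOC)c(OCOC)c2)c1[Li] | intermediate
11 | 2-bromo-3-{2-[3,4-bis(methoxymethoxy)phenyl]ethyl}-1,5-bis(methoxymethoxy)-4-(3-methylbut-2-enyl)benzene | COCOc1cc(OCOC)c(CC=C(C)C)c(CCc2ccc(OCOC)c(OCOC)c2)c1Br | intermediate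
12 | {2-{2-[3,4-bis(methoxymethoxy)phenyl]ethyl}-4,6-bis(methoxymethoxy)-3-(3-methylbut-2-enyl)phenyl}lithium (not isolated) | COCOc1cc(OCOC)c(CC=C(C)C)c(CCc2ccc(OCOC)c(OCOC)c2)c1[Li] | intermediate
13 | 2-{2-[3,4-bis(methoxymethoxy)phenyl]ethyl}-4,6-bis(methoxymethoxy)-3-(3-methylbut-2-enyl)benzaldehyde | COCOc1cc(OCOC)c(CC=C(C)C)c(CCc2ccc(OCOC)c(OCOC)c2)c1C=O | intermediate
14 | 2-{2-[3,4-bis(methoxymethoxy)phenyl]ethyl}-6-hydroxy-4-(methoxymethoxy)-3-(3-methylbut-2-enyl)benzaldehyde | Oc1cc(OCOC)c(CC=C(C)C)c(CCc2ccc(OCOC)c(OCOC)c2)c1C=O | intermediate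
15 | ethyl 2-bromo-2-methylpropanoate | CCOC(=O)C(C)(C)Br | starting material
16 | ethyl 2-[3-{2-[3,4-bis(methoxymethoxy)phenyl]ethyl}-2-formyl-5-(methoxymethoxy)-4-(3-methylbut-2-enyl)phenoxy]-2-methylpropanoate | CCOC(=O)C(C)(C)Oc1cc(OCOC)c(CC=C(C)C)c(CCc2ccc(OCOC)c(OCOC)c2)c1C=O | intermediate
17 | 2-[3-{2-[3,4-bis(methoxymethoxy)phenyl]ethyl}-2-(hydroxymethyl)-5-(methoxymethoxy)-4-(3-methylbut-2-enyl)phenoxy]-2-methylpropan-1-ol | OCC(C)(C)Oc1cc(OCOC)c(CC=C(C)C)c(CCc2ccc(OCOC)c(OCOC)c2)c1CO | intermediate
18 | 2-[3-{2-[3,4-bis(methoxymethoxy)phenyl]ethyl}-2-formyl-5-(methoxymethoxy)-4-(3-methylbut-2-enyl)phenoxy]-2-methylpropanal | CC(C)=CCc1c(OCOC)cc(OC(C)(C)C=O)c(C=O)c1CCc1ccc(OCOC)c(OCOC)c1 | intermediate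
19 | (3S)-5-{2-[3,4-bis(methoxymethoxy)phenyl]ethyl}-3-hydroxy-7-(methoxymethoxy)-2,2-dimethyl-6-(3-methylbut-2-enyl)chroman-4-one | CC(C)=CCc1c(OCOC)cc2c(c1CCc1ccc(OCOC)c(OCOC)c1)C(=O)[C@@H](O)C(C)(C)O2 | intermediate
20 | (3R,4R)-5-{2-[3,4-bis(methoxymethoxy)phenyl]ethyl}-7-(methoxymethoxy)-2,2-dimethyl-6-(3-methylbut-2-enyl)chromane-3,4-diol | CC(C)=CCc1c(OCOC)cc2c(c1CCc1ccc(OCOC)c(OCOC)c1)[C@@H](O)[C@@H](O)C(C)(C)O2 | intermediate
21 | (3R,4R)-5-{2-[3,4-bis(methoxymethoxy)phenyl]ethyl}-7-(methoxymethoxy)-2,2-dimethyl-6-(3-methylbut-2-enyl)chromane-3,4-diyl thionocarbonate | CC(C)=CCc1c(OCOC)cc2c(c1CCc1ccc(OCOC)c(OCOC)c1)[C@H]1OC(=S)O[C@H]1C(C)(C)O2 | intermediate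
22 | O-{(3R)-5-{2-[3,4-bis(methoxymethoxy)phenyl]ethyl}-7-(methoxymethoxy)-2,2-dimethyl-6-(3-methylbut-2-enyl)chroman-3-yl} S-(tributylstannyl) thiocarbonate (not isolated) | CC(C)=CCc1c(OCOC)cc2c(c1CCc1ccc(OCOC)c(OCOC)c1)C[C@@H](OC(=O)S[Sn](CCCC)(CCCC)CCCC)C(C)(C)O2 | intermediate
23 | (3R)-5-{2-[3,4-bis(methoxymethoxy)phenyl]ethyl}-7-(methoxymethoxy)-2,2-dimethyl-6-(3-methylbut-2-enyl)chroman-3-ol | CC(C)=CCc1c(OCOC)cc2c(c1CCc1ccc(OCOC)c(OCOC)c1)C[C@@H](O)C(C)(C)O2 | intermediate
24 | (3R)-5-[2-(3,4-dihydroxyphenyl)ethyl]-2,2-dimethyl-6-(3-methylbut-2-enyl)chromane-3,7-diol | CC(C)=CCc1c(O)cc2c(c1CCc1ccc(O)c(O)c1)C[C@@H](O)C(C)(C)O2 | target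

Total step count: 16. Longest linear sequence: 15 steps (steps 1–3 and 5–16, from 1 to 24); step 4 is the one-step side branch.

Steps most likely to fail

1. Step 12 (carries the label). Carbene addition to the electron-rich, doubly flanked aryl aldehyde may be slow. The carbene may instead engage the aliphatic aldehyde, which would reverse the donor and acceptor roles or expel the aryloxide from its enaminol. Enantioface control may be weak, and the C3–H next to the ketone may epimerise. The fallback uses known chemistry, sets out from 14 and comes back at 23, so that 16–22 are bypassed. Addition of 2-methylprop-1-enylmagnesium bromide (excess, THF, 0 °C) to the aldehyde gives 3-{2-[3,4-bis(methoxymethoxy)phenyl]ethyl}-2-(1-hydroxy-3-methylbut-2-enyl)-5-(methoxymethoxy)-4-(3-methylbut-2-enyl)phenol F1. Warming in toluene with a trace of pyridinium p-toluenesulfonate dehydrates it to the ortho-quinone methide, which closes by oxa-6π electrocyclisation to 5-{2-[3,4-bis(methoxymethoxy)phenyl]ethyl}-7-(methoxymethoxy)-2,2-dimethyl-6-(3-methylbut-2-enyl)-2H-chromene F2. Jacobsen epoxidation follows, with (R,R)-[N,N′-bis(3,5-di-tert-butylsalicylidene)cyclohexane-1,2-diaminato]manganese chloride, NaOCl and 4-phenylpyridine N-oxide in CH2Cl2 at 0 °C. The conjugated cis double bond of the chromene should react ahead of the isolated prenyl alkene and give (3R,4R)-5-{2-[3,4-bis(methoxymethoxy)phenyl]ethyl}-3,4-epoxy-7-(methoxymethoxy)-2,2-dimethyl-6-(3-methylbut-2-enyl)chromane F3; the mirror-image complex is used if the sense is opposite. LiAlH4 (THF, 0 °C) then delivers hydride to the benzylic C4, away from the neopentyl-like C3, and gives 23.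

2. Step 8. Discrimination among the four acetals may be poor, so that a second acetal is lost or the cleavage stalls before completion. The fallback sets out from 13 and comes back at 14, and takes its selectivity from protection instead of deprotection. All four acetals are removed (HCl, MeOH, 40 °C, short exposure) to give 2-[2-(3,4-dihydroxyphenyl)ethyl]-4,6-dihydroxy-3-(3-methylbut-2-enyl)benzaldehyde F4. Three phenols are then re-protected with MOMCl (3.1 equiv) and i-Pr2NEt in CH2Cl2 at 0 °C. The phenol hydrogen-bonded to the formyl group is the least nucleophilic and should stay free, which returns 14.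

3. Step 6. The aryl nucleophile may attack the tertiary terminus of the prenyl electrophile (SN2′) and give the 1,1-dimethylallyl isomer; both bromines may exchange; or the aryllithium may be quenched by a proton. The fallback sets out from 8 and comes back at 11. The same mono-aryllithium (n-BuLi, THF, –78 °C, CuBr·SMe2 cat.) is trapped with allyl bromide, whose two termini are identical, to give 2-bromo-3-{2-[3,4-bis(methoxymethoxy)phenyl]ethyl}-1,5-bis(methoxymethoxy)-4-(prop-2-enyl)benzene F5. Olefin cross-metathesis with 2-methylbut-2-ene as co-solvent and the second-generation Grubbs catalyst in CH2Cl2 at 40 °C converts allyl into prenyl and returns 11.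

Further compounds
F1 | step 12 | 3-{2-[3,4-bis(methoxymethoxy)phenyl]ethyl}-2-(1-hydroxy-3-methylbut-2-enyl)-5-(methoxymethoxy)-4-(3-methylbut-2-enyl)phenol | Oc1cc(OCOC)c(CC=C(C)C)c(CCc2ccc(OCOC)c(OCOC)c2)c1C(O)C=C(C)C
F2 | step 12 | 5-{2-[3,4-bis(methoxymethoxy)phenyl]ethyl}-7-(methoxymethoxy)-2,2-dimethyl-6-(3-methylbut-2-enyl)-2H-chromene | CC(C)=CCc1c(OCOC)cc2OC(C)(C)C=Cc2c1CCc1ccc(OCOC)c(OCOC)c1
F3 | step 12 | (3R,4R)-5-{2-[3,4-bis(methoxymethoxy)phenyl]ethyl}-3,4-epoxy-7-(methoxymethoxy)-2,2-dimethyl-6-(3-methylbut-2-enyl)chromane | CC(C)=CCc1c(OCOC)cc2c(c1CCc1ccc(OCOC)c(OCOC)c1)[C@H]1O[C@H]1C(C)(C)O2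
F4 | step 8 | 2-[2-(3,4-dihydroxyphenyl)ethyl]-4,6-dihydroxy-3-(3-methylbut-2-enyl)benzaldehyde | Oc1cc(O)c(CC=C(C)C)c(CCc2ccc(O)c(O)c2)c1C=O
F5 | step 6 | 2-bromo-3-{2-[3,4-bis(methoxymethoxy)phenyl]ethyl}-1,5-bis(methoxymethoxy)-4-(prop-2-enyl)benzene | COCOc1cc(OCOC)c(CC=C)c(CCc2ccc(OCOC)c(OCOC)c2)c1Br
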